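**Retrosynthetic overview**
1. Target ⇒ epoxy tetraol; the last step puts both angelates on (O2 and O8) at once.
2. Epoxy tetraol ⇒ lactol + 3-bromo-3-methylbutan-2-one: aldol forms C8–C9 (C8 set by the cis C1 alkoxide), 1,3-syn reduction sets C10, bromohydrin closure gives the side-chain oxirane.
3. Lactol ⇒ cis-fused α-methylene keto lactone: Luche reduction (C2), hydroxyl-directed epoxidation (C3), chloride opening (C4), i-Bu2AlH.
4. Keto lactone ⇒ keto acid by an anodic, iodide-mediated C1–O lactonization (key step, new), which places the oxygen cis to the side chain; keto acid ⇒ (S)-carvone by allylic chlorination and two oxidations.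
5. Ring order: cyclohexane bought in (S)-carvone → lactone ring (step 4) → ring oxirane (step 6, opened in step 7) → lactone/lactol opened (step 9) → side-chain oxirane (step 10).

Assumption: the SMILES is read as the (1S,2S,3S,4S,6R,8S,10R) isomer with two (Z)-2-methylbut-2-enoates (angelates); labels C1–C14 are bisabolane positions of the target (ring C1–C6 with C1–OH, C2–OAng, C3(Me)OH, C4–Cl; C6 bears C7(=C14H2)–C8–C9–C10–C11).

**Step 1**
Reactants: 1 (S)-(+)-carvone
Product: 2 10-chlorocarvone [(5S)-5-(3-chloroprop-1-en-2-yl)-2-methylcyclohex-2-en-1-one]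
Conditions: Ca(OCl)2, CO2 (solid), CH2Cl2/H2O, 0 °C
Reagents that add atoms: calcium hypochlorite, [Ca+2].[O-]Cl.[O-]Cl
Why: Ene-type allylic chlorination by HOCl attacks only the electron-rich 1,1-disubstituted alkene (the enone alkene is inert) and leaves the bought stereocentre untouched.

**Step 2**
Reactants: 2 10-chlorocarvone
Product: 3 enal 2-[(1S)-4-methyl-5-oxocyclohex-3-en-1-yl]prop-2-enal
Conditions: Me3NO (anhydrous), NaI (10 mol %), NaHCO3, DMSO, 35 °C
Reagents that add atoms: trimethylamine N-oxide, C[N+](C)(C)[O-]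
Why: Ganem (amine N-oxide, Kornblum-type) oxidation: SN2 of the N-oxide on the iodide-activated allylic halide, then elimination of the alkoxyammonium salt, gives the enal under conditions too mild to move the C7=C14 bond.

**Step 3**
Reactants: 3 enal
Product: 4 keto acid 2-[(1S)-4-methyl-5-oxocyclohex-3-en-1-yl]prop-2-enoic acid
Conditions: NaClO2, NaH2PO4, 2-methylbut-2-ene, t-BuOH/H2O, 0 °C → rt
Reagents that add atoms: sodium chlorite, [Na+].[O-]Cl=O
Why: Pinnick oxidation takes the enal to the acrylic acid while 2-methylbut-2-ene removes HOCl, so both alkenes survive.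

**Step 4**
Reactants: 4 keto acid
Product: 6 cis-fused keto lactone (3aR,7aS)-6-methyl-3-methylidene-3a,4-dihydro-1-benzofuran-2,7(3H,7aH)-dione, via iodo keto acid 5 (not isolated)
Conditions: undivided cell, graphite anode, Pt cathode, n-Bu4NI (20 mol %), 2,6-lutidine (0.5 equiv), MeCN/H2O 19:1, 5 mA cm⁻², 2.4 F mol⁻¹, rt
Reagents that add atoms: none
Why: Proposed new method: iodide-mediated anodic dehydrogenative oxylactonization at the α′-position of a cross-conjugated enone with a tethered acrylic acid — I2/hypoiodite made at the anode iodinates the kinetic α′-enol at C1 anti to the C6 substituent (5), the tethered carboxylate (base supplied by cathodic H2 evolution) displaces iodide with inversion, so the new C1–O bond lies syn to C6–C7 in a cis-fused γ-lactone (expected also to be the favoured ring fusion, C1 being epimerisable), and iodide returns to the cycle; closest known reaction types are hypoiodite-catalysed oxylactonization of keto acids with peroxide oxidants and iodide-mediated electrochemical α-acyloxylation of simple ketones.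

**Step 5**
Reactants: 6 cis-fused keto lactone
Product: 7 allylic alcohol (3aR,7R,7aS)-7-hydroxy-6-methyl-3-methylidene-3a,4,7,7a-tetrahydro-1-benzofuran-2(3H)-one
Conditions: NaBH4, CeCl3·7H2O, MeOH, −78 °C
Reagents that add atoms: none
Why: Luche 1,2-reduction: hydride adds anti to the pseudoaxial C1–O on the open top face, so C2–OH is cis to C1–O (the carvone → cis-carveol sense); −78 °C and CeCl3 suppress conjugate reduction of the α-methylene lactone.

**Step 6**
Reactants: 7 allylic alcohol
Product: 8 epoxy alcohol lactone (7 with a 3,4-oxirane on the face of C2–OH and the lactone C1–O)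
Conditions: VO(acac)2 (5 mol %), t-BuOOH, CH2Cl2, 0 °C → rt
Reagents that add atoms: tert-butyl hydroperoxide, CC(C)(C)OO
Why: Hydroxyl-directed vanadium-catalysed epoxidation (Sharpless–Michaelson) delivers oxygen syn to C2–OH and so fixes C3–O; the electron-poor α-methylene lactone alkene does not react.

**Step 7**
Reactants: 8 epoxy alcohol lactone
Product: 9 chlorohydrin lactone (3aR,5S,6S,7S,7aS)-5-chloro-6,7-dihydroxy-6-methyl-3-methylidenehexahydro-1-benzofuran-2(3H)-one
Conditions: LiCl, AcOH, THF, rt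
Reagents that add atoms: lithium chloride, [Li+].[Cl-]
Why: SN2 opening of the 2,3-epoxy alcohol by chloride at the secondary, distal carbon C4 (trans-diaxial, Fürst–Plattner) inverts C4 and leaves the tertiary C3–OH on the face of C2–OH.

**Step 8**
Reactants: 9 chlorohydrin lactone
Product: 10 lactol (3aR,5S,6S,7S,7aS)-5-chloro-6-methyl-3-methylideneoctahydro-1-benzofuran-2,6,7-triol (anomer mixture)
Conditions: i-Bu2AlH (3.2 equiv), CH2Cl2, −78 °C; aqueous potassium sodium tartrate
Reagents that add atoms: none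
Why: Partial lactone reduction at −78 °C stops at the aluminium acetal, giving the lactol that holds C8 at aldehyde level with C1–O already cis to the side chain.

**Step 9**
Reactants: 10 lactol; 11 3-bromo-3-methylbutan-2-one
Product: 14 aldol (1S,2S,3S,4S,6R)-6-[(3S)-6-bromo-3-hydroxy-6-methyl-5-oxohept-1-en-2-yl]-4-chloro-3-methylcyclohexane-1,2,3-triol, via lithium enolate 12 (not isolated), via trilithium alkoxide aldehyde 13 (not isolated)
Conditions: 11, LiN(i-Pr)2, THF, −78 °C; 10 pretreated with LiN(SiMe3)2 (3.0 equiv), THF, −78 °C; combine, −78 °C, 1 h; AcOH, −78 °C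
Reagents that add atoms: none
Why: Lithium enolate aldol on the ring-opened lactolate under 1,4-chelation control: the axial C1 alkoxide (with the syn-axial C3 alkoxide) binds the s-trans aldehyde oxygen beneath the ring and screens that face, so 12 adds from the C5 side to give 8S; this sense rests on a hand-built conformational model and is not proven. −78 °C and the cold acid quench keep the ring chlorohydrin and the tertiary bromide intact.

**Step 10**
Reactants: 14 aldol
Product: 17 epoxy tetraol (1S,2S,3S,4S,6R)-4-chloro-6-{(3S)-4-[(2R)-3,3-dimethyloxiran-2-yl]-3-hydroxybut-1-en-2-yl}-3-methylcyclohexane-1,2,3-triol, via boron chelate 15 (not isolated), via bromohydrin 16 (not isolated)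
Conditions: Et2BOMe, THF/MeOH 4:1, −78 °C; NaBH4, −78 °C, 3 h; then K2CO3 (1.1 equiv), MeOH, −20 °C
Reagents that add atoms: none
Why: Narasaka–Prasad reduction (axial hydride attack on the six-membered boron chelate) gives the 1,3-syn diol, i.e. 10R from 8S; the tertiary bromohydrin then closes by intramolecular Williamson displacement with the C10–O bond retained, and it should do so much faster than the secondary ring chlorohydrin under 1.1 equiv of K2CO3 at −20 °C.

**Step 11**
Reactants: 17 epoxy tetraol; 18 angelic acid [(2Z)-2-methylbut-2-enoic acid]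
Product: 20 CNP0158207.1, via mixed anhydride 19 (not isolated)
Conditions: 18 (2.6 equiv), 2,4,6-Cl3C6H2COCl, Et3N, toluene, rt, 2 h; then 17, 70 °C
Reagents that add atoms: none
Why: Yamaguchi-type mixed-anhydride esterification without DMAP (Et3N buffer) keeps the Z geometry and should acylate the allylic C8–OH and the equatorial C2–OH ahead of the axial, hydrogen-bonded C1–OH and the tertiary C3–OH.

**Compound list**
1 | (S)-(+)-carvone, (5S)-2-methyl-5-(prop-1-en-2-yl)cyclohex-2-en-1-one | C=C(C)[C@H]1CC=C(C)C(=O)C1 | starting material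
2 | 10-chlorocarvone, (5S)-5-(3-chloroprop-1-en-2-yl)-2-methylcyclohex-2-en-1-one | C=C(CCl)[C@H]1CC=C(C)C(=O)C1 | intermediate
3 | 2-[(1S)-4-methyl-5-oxocyclohex-3-en-1-yl]prop-2-enal | C=C(C=O)[C@H]1CC=C(C)C(=O)C1 | intermediate
4 | 2-[(1S)-4-methyl-5-oxocyclohex-3-en-1-yl]prop-2-enoic acid | C=C(C(=O)O)[C@H]1CC=C(C)C(=O)C1 | intermediate
5 | 2-[(1R,2R)-2-iodo-4-methyl-3-oxocyclohex-4-en-1-yl]prop-2-enoic acid (iodine trans to the side chain) | C=C(C(=O)O)[C@H]1CC=C(C)C(=O)[C@@H]1I | intermediate
6 | (3aR,7aS)-6-methyl-3-methylidene-3a,4-dihydro-1-benzofuran-2,7(3H,7aH)-dione (cis-fused) | C=C1C(=O)O[C@@H]2C(=O)C(C)=CC[C@H]12 | intermediate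
7 | (3aR,7R,7aS)-7-hydroxy-6-methyl-3-methylidene-3a,4,7,7a-tetrahydro-1-benzofuran-2(3H)-one (C2–OH cis to lactone C1–O) | C=C1C(=O)O[C@@H]2[C@H](O)C(C)=CC[C@H]12 | intermediate
8 | epoxy alcohol lactone: 7 with a 3,4-oxirane syn to C2–OH and the lactone C1–O | C=C1C(=O)O[C@@H]2[C@H](O)[C@]3(C)O[C@@H]3C[C@H]12 | intermediate
9 | (3aR,5S,6S,7S,7aS)-5-chloro-6,7-dihydroxy-6-methyl-3-methylidenehexahydro-1-benzofuran-2(3H)-one | C=C1C(=O)O[C@@H]2[C@H](O)[C@](C)(O)[C@@H](Cl)C[C@H]12 | intermediate
10 | (3aR,5S,6S,7S,7aS)-5-chloro-6-methyl-3-methylideneoctahydro-1-benzofuran-2,6,7-triol (lactol, anomer mixture) | C=C1C(O)O[C@@H]2[C@H](O)[C@](C)(O)[C@@H](Cl)C[C@H]12 | intermediate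
11 | 3-bromo-3-methylbutan-2-one | CC(=O)C(C)(C)Br | starting material
12 | lithium 3-bromo-3-methylbut-1-en-2-olate | [Li+].C=C([O-])C(C)(C)Br | intermediate
13 | trilithium (1S,2S,3S,4S,6R)-4-chloro-3-methyl-6-(3-oxoprop-1-en-2-yl)cyclohexane-1,2,3-triolate | [Li+].[Li+].[Li+].C=C(C=O)[C@H]1C[C@H](Cl)[C@@](C)([O-])[C@@H]([O-])[C@H]1[O-] | intermediate
14 | (1S,2S,3S,4S,6R)-6-[(3S)-6-bromo-3-hydroxy-6-methyl-5-oxohept-1-en-2-yl]-4-chloro-3-methylcyclohexane-1,2,3-triol | C=C([C@H](CC(=O)C(C)(C)Br)O)[C@H]1C[C@H](Cl)[C@@](C)(O)[C@@H](O)[C@H]1O | intermediate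
15 | O8-diethylboryl chelate of 14 | C=C([C@H](CC(=O)C(C)(C)Br)OB(CC)CC)[C@H]1C[C@H](Cl)[C@@](C)(O)[C@@H](O)[C@H]1O | intermediate
16 | (1S,2S,3S,4S,6R)-6-[(3S,5R)-6-bromo-3,5-dihydroxy-6-methylhept-1-en-2-yl]-4-chloro-3-methylcyclohexane-1,2,3-triol | C=C([C@H](C[C@@H](O)C(C)(C)Br)O)[C@H]1C[C@H](Cl)[C@@](C)(O)[C@@H](O)[C@H]1O | intermediate
17 | (1S,2S,3S,4S,6R)-4-chloro-6-{(3S)-4-[(2R)-3,3-dimethyloxiran-2-yl]-3-hydroxybut-1-en-2-yl}-3-methylcyclohexane-1,2,3-triol | C=C([C@H](C[C@H]1OC1(C)C)O)[C@H]1C[C@H](Cl)[C@@](C)(O)[C@@H](O)[C@H]1O | intermediate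
18 | angelic acid, (2Z)-2-methylbut-2-enoic acid | C/C=C(/C)C(=O)O | starting material
19 | (2Z)-2-methylbut-2-enoic 2,4,6-trichlorobenzoic anhydride | C/C=C(/C)C(=O)OC(=O)c1c(Cl)cc(Cl)cc1Cl | intermediate
20 | CNP0158207.1, (1S,2S,3S,4S,6R,8S,10R)-4-chloro-10,11-epoxy-1,3-dihydroxybisabol-7(14)-ene-2,8-diyl bis[(2Z)-2-methylbut-2-enoate] | C=C([C@H](C[C@H]1OC1(C)C)OC(=O)/C(C)=C\C)[C@H]1C[C@H](Cl)[C@@](C)(O)[C@@H](OC(=O)/C(C)=C\C)[C@H]1O | target

**Totals**
Total steps: 11. Longest linear sequence: 11 steps from (S)-carvone (11 and 18 are bought).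

**Three steps most likely to fail**

Step 4 (the new anodic oxylactonization). The enone may be iodinated at the γ-position instead of α′, the ring fusion may not be purely cis, or the acrylic acid may be over-oxidized. The fallback uses known chemistry, sets out from 4 and comes back at 6. The dianion of 4 (LiN(i-Pr)2, THF, −78 °C) is hydroxylated with MoO5·py·HMPA anti to the side chain to give the trans α′-hydroxy keto acid F1. An intramolecular Mitsunobu lactonization (PPh3, DIAD, THF, 0 °C) then closes the lactone with inversion at C1 and gives 6.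

Step 9 (facial selectivity of the aldol at C8). The chelation argument rests on a 1,4-relationship and may give a low ratio or the opposite face. The fallback sets out from 10 and comes back at 20. The 8R aldol F2 is reduced anti (Me4NBH(OAc)3, MeCN/AcOH, −30 °C) and closed with K2CO3 in MeOH to the 8R,10R epoxy tetraol F3. Mitsunobu esterification with 18 (PPh3, DIAD, toluene, 0 °C) at the allylic C8–OH, the least hindered secondary hydroxyl, inverts C8 and gives the 8-angelate F4. O2 is then acylated with 19 as in step 11 to reach 20.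

Step 11 (site selectivity of the double angeloylation). C1–OH may compete with C2–OH, and the chlorohydrin and oxirane limit the choice of base and acid. The fallback sets out from 17 and comes back at 20. Heating 17 with Bu2SnO (toluene, reflux, water removal) gives the O1,O2-dibutylstannylene acetal F5. This is acylated by 19 at rt only at the equatorial O2 to give the 2-angelate F6. The remaining allylic C8–OH is then esterified with 19 (1.3 equiv, Et3N, toluene, 60 °C) to give 20.

**Further compounds**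
F1 | step 4 | 2-[(1R,2R)-2-hydroxy-4-methyl-3-oxocyclohex-4-en-1-yl]prop-2-enoic acid (OH trans to the side chain) | C=C(C(=O)O)[C@H]1CC=C(C)C(=O)[C@@H]1O
F2 | step 9 | 8R epimer of 14 | C=C([C@@H](CC(=O)C(C)(C)Br)O)[C@H]1C[C@H](Cl)[C@@](C)(O)[C@@H](O)[C@H]1O
F3 | step 9 | 8R,10R epimer of 17 | C=C([C@@H](C[C@H]1OC1(C)C)O)[C@H]1C[C@H](Cl)[C@@](C)(O)[C@@H](O)[C@H]1O
F4 | step 9 | 8-O-angelate of 17 (8S, O2 free) | C=C([C@H](C[C@H]1OC1(C)C)OC(=O)/C(C)=C\C)[C@H]1C[C@H](Cl)[C@@](C)(O)[C@@H](O)[C@H]1O
F5 | step 11 | O1,O2-dibutylstannylene acetal of 17 | C=C([C@H](C[C@H]1OC1(C)C)O)[C@H]1C[C@H](Cl)[C@@](C)(O)[C@H]2O[Sn](CCCC)(CCCC)O[C@@H]12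
F6 | step 11 | 2-O-angelate of 17 (C8–OH free) | C=C([C@H](C[C@H]1OC1(C)C)O)[C@H]1C[C@H](Cl)[C@@](C)(O)[C@@H](OC(=O)/C(C)=C\C)[C@H]1O
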